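In a one-step world each substrate goes to its own product, and two rates are all you compare. The summer run is this same flask, followed so far.

common to all: free catalyst 20 mM; added ligand 60 mM
- summer: left-handed substrate 1 M; right-handed substrate 1 M; reagent 2.5 M (fed, over 50 min); the very flask that is asked about, followed so far; the fed solution adds 0.20 times the starting volume
- flask: left-handed substrate 1.0 M; right-handed substrate 1.0 M; reagent 2.50 M (fed, over 50 min); the fed solution adds 0.20 times the starting volume; time 1.5 h

summer run (percent of the left-handed substrate and right-handed substrate together charged)

| time / min | left-handed substrate / % | right-handed substrate / % | left-handed product / % |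
|---|---|---|---|
| 5.00 | 49.5 | 49.8 | 0.3 |
| 12.0 | 49.1 | 49.2 | 1.1 |
| 25.0 | 47.6 | 48.8 | 2.7 |
| 40.0 | 45.6 | 47.2 | 5.0 |

(each reading ± 0.3 percentage points)

1. part of the left-handed substrate and right-handed substrate charged together that has reacted at 1.5 h
2. excess of left-handed product over right-handed product in the product at 1.5 h
3. excess of right-handed substrate over left-handed substrate among what is left of the two at 1.5 h

- free catalyst is single-handed; left-handed substrate and right-handed substrate are mirror images of each other, charged as a racemate, each of them at the stated concentration
- every charge counts on the volume at the start, and the solution that is fed holds the whole dose
- an excess is the difference of the two amounts in percent of their sum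
- an excess is below zero if the other one leads

Suppose both products come from the same catalyst and reagent. Those then cancel. The rate of left-handed product over that of right-handed product is s times c(left-handed substrate)/c(right-handed substrate).

Now turn the question round. For right-handed product to be made faster, the excess of right-handed substrate must pass s minus one over s plus one.

Read s from the summer run. At 40.0 min the balance leaves 2.20% of right-handed product. With equal substrates, the first answer is 2.27. But right-handed substrate already leads. Put the mean substrate ratio back in and go round once more: 2.31. This s, the selectivity factor, is the ratio of the two rates at equal substrates. Each reading scatters by 0.3 percentage points, so s is rough.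

The opposite outcome needs a substrate excess of 39.6%. The summer run shows 1.72% at 40.0 min, far less. Holding that excess to the asked time, I reckon eP at 38.2%.

The forecast, with “a selectivity of about 1.7–2.2”, gave c 17.4%, eS 5.8% and eP 28%, lower than my figure.

The flask gives c 17.6%, eP 40.5%, eS 2.45%.

    reagent + free catalyst + left-handed substrate → free catalyst + left-handed product (k = 0.490 /M²/min)
    reagent + free catalyst + right-handed substrate → free catalyst + right-handed product (k = 0.200 /M²/min)
    left-handed substrate ⇌ right-handed substrate (k = 0.0190 /min)
    free catalyst + added ligand ⇌ idle complex (K = 12.0 /M, k = 0.470 /M/min)
    free catalyst ⇌ dormant form (K = 2.00, k = 0.0250 /min)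
    2 free catalyst → spent catalyst (k = 0.620 /M/min)

At 1.5 h the substrate excess in this flask stands at 2.45%, far below 39.6%. Now take the neighbour flask, with 0.24 M of added ligand. At 1.50 h its idle complex holds 41.1% of the catalyst charged, against 13.4% in this flask, and its c falls to 13.2%. With s and its substrate excess of 1.94%, the same reckoning gives 37.9%. The neighbour flask gives eP 40.9%.

The numbers in the tables were computed for substances that don't exist; noise was put on by code.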